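The lactone ring of the phthalide is read as one molecule of carbon dioxide spliced between aromatic C7a and benzylic C3. The precursor is therefore an open-chain 1-alkynyl-2-bromo-3,5-dimethoxybenzene that already carries the complete spiroketal chain and holds C3 at the alkyne oxidation level. In one pot, bromine–lithium exchange and carboxylation form the C7a–C1 bond, and the carboxylate oxygen then adds 5-exo-dig to the alkyne to form the O2–C3 bond, giving a (Z)-3-alkylidenephthalide whose asymmetric hydrogenation sets C3. The spiroketal is assembled from acetone dimethylhydrazone and two (S)-epoxides.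

Key step: step 6

Remarks on the chemistry:
- The spiro carbon of a 1,6-dioxaspiro[4.4]nonane is under thermodynamic control with little bias. Step 5 is therefore expected to give the (5R) ketal together with its (5S) epimer. It is assumed that the two are separable by chromatography and that steps 6 and 7, which are run without added acid, do not re-equilibrate this centre.
- The antipode of the SpinPHOX ligand that gives the (3R) phthalide is assumed to be identified on a simple 3-alkylidenephthalide before step 7.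

Step 1
Reactants: 1 6-chlorohex-1-yne
Product: 2 (6-chlorohex-1-yn-1-yl)trimethylsilane
Conditions: n-BuLi, THF, −78 °C; TMSCl, −78 °C to rt
Reagents that add atoms: chlorotrimethylsilane, C[Si](C)(C)Cl
Why: Acetylide formation is far faster than attack on the primary chloride at −78 °C, and C-silylation of the lithium acetylide masks the acidic C–H for the Grignard chemistry of step 2 (alkyne silylation).

Step 2
Reactants: 2 (6-chlorohex-1-yn-1-yl)trimethylsilane; 3 (S)-epichlorohydrin
Product: 6 (S)-2-(hept-6-yn-1-yl)oxirane, via Grignard reagent 4 (not isolated), via chlorohydrin 5 (not isolated)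
Conditions: Mg, I2 (cat.), THF, reflux; 3, CuI (10 mol%), −30 to 0 °C; then MeOH, K2CO3, rt
Reagents that add atoms: none
Why: Copper-catalysed Grignard opening of the epoxide of 3 at its CH2 terminus leaves the stereocentre untouched, and base then closes the chlorohydrin alkoxide onto the CH2Cl carbon and cleaves the C–Si bond by methanolysis, so that the (S) centre of 3 becomes the (S) centre of 6 (Grignard–epichlorohydrin homologation to a terminal epoxide).

Step 3
Reactants: 7 1-iodo-3,5-dimethoxybenzene
Product: 8 2-bromo-1-iodo-3,5-dimethoxybenzene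
Conditions: NBS, MeCN, 0 °C to rt
Reagents that add atoms: N-bromosuccinimide, O=C1CCC(=O)N1Br
Why: Electrophilic aromatic bromination of a 5-substituted 1,3-dimethoxybenzene should go para to one methoxy group and ortho to the other, next to iodine, and not between the two methoxy groups.

Step 4
Reactants: 6 (S)-2-(hept-6-yn-1-yl)oxirane; 8 2-bromo-1-iodo-3,5-dimethoxybenzene
Product: 9 (S)-2-[7-(2-bromo-3,5-dimethoxyphenyl)hept-6-yn-1-yl]oxirane
Conditions: PdCl2(PPh3)2 (2 mol%), CuI (4 mol%), Et3N, THF, rt
Reagents that add atoms: none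
Why: Sonogashira coupling, in which zerovalent palladium inserts much faster into the C–I than into the C–Br bond at room temperature, so the bromide is kept for step 6 and the epoxide survives the amine base.

Step 5
Reactants: 10 acetone N,N-dimethylhydrazone; 11 (S)-propylene oxide; 9 (S)-2-[7-(2-bromo-3,5-dimethoxyphenyl)hept-6-yn-1-yl]oxirane
Product: 15 (2S,5R,7S)-2-[7-(2-bromo-3,5-dimethoxyphenyl)hept-6-yn-1-yl]-7-methyl-1,6-dioxaspiro[4.4]nonane, via lithium alkoxide 12 (not isolated), via bis-adduct hydrazone 13 (not isolated), via keto diol 14 (not isolated)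
Conditions: 10, n-BuLi, THF, −78 to 0 °C; 11, 0 °C; n-BuLi, −78 to 0 °C; 9, 0 °C to rt; then 1 M HCl, rt; chromatography
Reagents that add atoms: none
Why: Corey–Enders type azaenolate alkylation, in which the lithiated hydrazone opens 11 at CH2, a second deprotonation at the remaining, less substituted α-methyl group allows opening of 9 at CH2, both carbinol centres come unchanged from the epoxides, and acid hydrolysis frees the 1,7-dihydroxy-4-ketone, which closes to the spiroketal under thermodynamic control; the (5R) isomer is separated from its (5S) epimer, which is re-equilibrated (PPTS, CH2Cl2) and recycled.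

Step 6
Reactants: 15 (2S,5R,7S)-2-[7-(2-bromo-3,5-dimethoxyphenyl)hept-6-yn-1-yl]-7-methyl-1,6-dioxaspiro[4.4]nonane
Product: 18 (Z)-5,7-dimethoxy-3-{6-[(2S,5R,7S)-7-methyl-1,6-dioxaspiro[4.4]nonan-2-yl]hexylidene}-2-benzofuran-1(3H)-one, via aryllithium 16 (not isolated), via lithium carboxylate 17 (not isolated)
Conditions: t-BuLi (2.1 equiv), THF, −78 °C; CO2 (dry gas), −78 °C to rt; then AcOH (1 equiv), DBU (1.5 equiv), MeCN, 70 °C
Reagents that add atoms: carbon dioxide, O=C=O
Why: Bromine–lithium exchange gives aryllithium 16, which adds to CO2 and so forms the C7a–C1 bond of carboxylate 17; after proton exchange (AcOH, DBU) the amidinium carboxylate adds through oxygen to the ring-bound alkyne carbon with anti protonation of the other one, which forms the O2–C3 bond. The closest known reaction types are the carboxylation of aryllithiums with CO2 and the amidine-base-catalysed cycloisomerisation of 2-alkynylbenzoic acids to (Z)-3-ylidenephthalides, here run in one flask. The five-membered lactone ring closes in the 5-exo-dig mode. No stereocentre is created; anti addition fixes the Z geometry of the exocyclic alkene, and C3 is set in step 7. The step needs 5-exo over 6-endo selectivity (phthalide versus isocoumarin), which the anionic attack on a non-activated alkyne should secure, since acids and electrophilic metals that favour the 6-endo path are absent. Two equivalents of t-BuLi destroy the tert-butyl bromide formed, so no alkyl halide is left to esterify 17, and the basic medium leaves the acid-labile spiro centre alone.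

Step 7
Reactants: 18 (Z)-5,7-dimethoxy-3-{6-[(2S,5R,7S)-7-methyl-1,6-dioxaspiro[4.4]nonan-2-yl]hexylidene}-2-benzofuran-1(3H)-one
Product: 19 (3R)-5,7-dimethoxy-3-{6-[(2S,5R,7S)-7-methyl-1,6-dioxaspiro[4.4]nonan-2-yl]hexyl}-2-benzofuran-1(3H)-one (CNP0380736.1)
Conditions: H2 (30 bar), [Ir(cod)(SpinPHOX)][B(3,5-(CF3)2C6H3)4] (1 mol%, ligand antipode for the 3R series), CH2Cl2, rt
Reagents that add atoms: none
Why: Iridium-catalysed asymmetric hydrogenation of the exocyclic enol-lactone alkene of a 3-ylidenephthalide, a known substrate class for this catalyst type, in which the chiral P,N ligand controls the face of hydrogen delivery to the Z alkene and so sets (3R), while the remote spiroketal centres have no influence and are not touched.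

Compound list
1 | 6-chlorohex-1-yne | C#CCCCCCl | starting material
2 | (6-chlorohex-1-yn-1-yl)trimethylsilane | C[Si](C)(C)C#CCCCCCl | intermediate
3 | (S)-epichlorohydrin, (S)-2-(chloromethyl)oxirane | ClC[C@@H]1CO1 | starting material
4 | [6-(trimethylsilyl)hex-5-yn-1-yl]magnesium chloride | C[Si](C)(C)C#CCCCC[Mg]Cl | intermediate
5 | (S)-1-chloro-9-(trimethylsilyl)non-8-yn-2-ol (magnesium alkoxide in the flask) | ClC[C@@H](O)CCCCCC#C[Si](C)(C)C | intermediate
6 | (S)-2-(hept-6-yn-1-yl)oxirane | C#CCCCCC[C@H]1CO1 | intermediate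
7 | 1-iodo-3,5-dimethoxybenzene | COc1cc(I)cc(OC)c1 | starting material
8 | 2-bromo-1-iodo-3,5-dimethoxybenzene | COc1cc(I)c(Br)c(OC)c1 | intermediate
9 | (S)-2-[7-(2-bromo-3,5-dimethoxyphenyl)hept-6-yn-1-yl]oxirane | COc1cc(OC)c(Br)c(c1)C#CCCCCC[C@H]1CO1 | intermediate
10 | acetone N,N-dimethylhydrazone | CC(C)=NN(C)C | starting material
11 | (S)-propylene oxide, (S)-2-methyloxirane | C[C@H]1CO1 | starting material
12 | lithium (S)-5-(2,2-dimethylhydrazinylidene)hexan-2-olate | CC(=NN(C)C)CC[C@H](C)[O-].[Li+] | intermediate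
13 | dilithium (2S,8S)-15-(2-bromo-3,5-dimethoxyphenyl)-5-(2,2-dimethylhydrazinylidene)pentadec-14-yne-2,8-diolate | COc1cc(OC)c(Br)c(c1)C#CCCCCC[C@H]([O-])CCC(=NN(C)C)CC[C@H](C)[O-].[Li+].[Li+] | intermediate
14 | (2S,8S)-15-(2-bromo-3,5-dimethoxyphenyl)-2,8-dihydroxypentadec-14-yn-5-one | COc1cc(OC)c(Br)c(c1)C#CCCCCC[C@H](O)CCC(=O)CC[C@H](C)O | intermediate
15 | (2S,5R,7S)-2-[7-(2-bromo-3,5-dimethoxyphenyl)hept-6-yn-1-yl]-7-methyl-1,6-dioxaspiro[4.4]nonane | COc1cc(OC)c(Br)c(c1)C#CCCCCC[C@H]1CC[C@@]2(CC[C@H](C)O2)O1 | intermediate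
16 | (2,4-dimethoxy-6-{7-[(2S,5R,7S)-7-methyl-1,6-dioxaspiro[4.4]nonan-2-yl]hept-1-yn-1-yl}phenyl)lithium | COc1cc(OC)c([Li])c(c1)C#CCCCCC[C@H]1CC[C@@]2(CC[C@H](C)O2)O1 | intermediate
17 | lithium 2,4-dimethoxy-6-{7-[(2S,5R,7S)-7-methyl-1,6-dioxaspiro[4.4]nonan-2-yl]hept-1-yn-1-yl}benzoate | COc1cc(OC)c(C(=O)[O-])c(c1)C#CCCCCC[C@H]1CC[C@@]2(CC[C@H](C)O2)O1.[Li+] | intermediate
18 | (Z)-5,7-dimethoxy-3-{6-[(2S,5R,7S)-7-methyl-1,6-dioxaspiro[4.4]nonan-2-yl]hexylidene}-2-benzofuran-1(3H)-one | COc1cc(OC)c2c(c1)/C(=C/CCCCC[C@H]1CC[C@@]3(CC[C@H](C)O3)O1)OC2=O | intermediate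
19 | (3R)-5,7-dimethoxy-3-{6-[(2S,5R,7S)-7-methyl-1,6-dioxaspiro[4.4]nonan-2-yl]hexyl}-2-benzofuran-1(3H)-one | COc1cc(OC)c2c(c1)[C@@H](CCCCCC[C@H]1CC[C@@]3(CC[C@H](C)O3)O1)OC2=O | target

Total step count: 7
Longest linear sequence: 6 steps (steps 1, 2, 4, 5, 6 and 7, from 6-chlorohex-1-yne); step 3 is a one-step side branch.

Steps most likely to fail

Step 6. The carboxylate may close in the 6-endo mode to the isocoumarin, or the aryllithium may be quenched before it captures CO2. The fallback builds the same enol lactone by the known palladium/copper coupling–cyclisation of an ortho-iodobenzoic acid with a terminal alkyne. It sets out from epoxide 6 and iodoarene 7 and comes back at 18. The lithium acetylide of 6 (n-BuLi, THF, −78 °C) is used in place of 9 in the sequence of step 5. This gives (2S,8S)-5-(2,2-dimethylhydrazinylidene)pentadec-14-yne-2,8-diol F1, then on acid hydrolysis (2S,8S)-2,8-dihydroxypentadec-14-yn-5-one F2, which closes to (2S,5R,7S)-2-(hept-6-yn-1-yl)-7-methyl-1,6-dioxaspiro[4.4]nonane F3 (separated from its 5-epimer as in step 5). Vilsmeier–Haack formylation of 7 (POCl3, DMF) gives 2-iodo-4,6-dimethoxybenzaldehyde F4. Pinnick oxidation (NaClO2, NaH2PO4, 2-methyl-2-butene, t-BuOH/H2O) gives 2-iodo-4,6-dimethoxybenzoic acid F5. F3 and F5 with PdCl2(PPh3)2, CuI and Et3N in DMF at 60 °C couple and cyclise to 18.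

Step 7. Facial selectivity of hydrogen delivery may be insufficient, or acid formed from the iridium hydride catalyst may re-equilibrate the spiro centre. The fallback sets C3 by ketone reduction instead of alkene hydrogenation. It sets out from 18 and comes back at 19. Aqueous NaOH in THF opens the enol lactone to 2,4-dimethoxy-6-{7-[(2S,5R,7S)-7-methyl-1,6-dioxaspiro[4.4]nonan-2-yl]heptanoyl}benzoic acid F6, handled as its sodium salt. Asymmetric transfer hydrogenation (RuCl[(R,R)-TsDPEN](p-cymene), HCO2Na, H2O/MeOH, 40 °C) should give 2-{(1R)-1-hydroxy-7-[(2S,5R,7S)-7-methyl-1,6-dioxaspiro[4.4]nonan-2-yl]heptyl}-4,6-dimethoxybenzoic acid F7. On mild acidification (NaH2PO4 buffer) F7 lactonises to 19.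

Step 5. The second deprotonation of the hydrazone alkoxide may be incomplete or go at the wrong α-carbon, or the epoxide opening by the azaenolate may stall. The fallback replaces the azaenolate by an acetylide and the ketone by an alkyne. It sets out from 9 and 11 and comes back at 15. Allenylmagnesium bromide opens 11 to (S)-hex-5-yn-2-ol F8. Its dilithio derivative (n-BuLi, 2 equiv, THF, −78 °C) opens 9 at CH2 in the presence of BF3·OEt2 to give (2S,8S)-15-(2-bromo-3,5-dimethoxyphenyl)pentadeca-5,14-diyne-2,8-diol F9. Double intramolecular hydroalkoxylation of the alkyne flanked by the two hydroxyl groups (AuCl, 5 mol%, CH2Cl2, rt) gives 15, with the same separation of spiro epimers.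

Further compounds
F1 | step 6 | (2S,8S)-5-(2,2-dimethylhydrazinylidene)pentadec-14-yne-2,8-diol | C#CCCCCC[C@H](O)CCC(=NN(C)C)CC[C@H](C)O
F2 | step 6 | (2S,8S)-2,8-dihydroxypentadec-14-yn-5-one | C#CCCCCC[C@H](O)CCC(=O)CC[C@H](C)O
F3 | step 6 | (2S,5R,7S)-2-(hept-6-yn-1-yl)-7-methyl-1,6-dioxaspiro[4.4]nonane | C#CCCCCC[C@H]1CC[C@@]2(CC[C@H](C)O2)O1
F4 | step 6 | 2-iodo-4,6-dimethoxybenzaldehyde | COc1cc(OC)c(C=O)c(I)c1
F5 | step 6 | 2-iodo-4,6-dimethoxybenzoic acid | COc1cc(OC)c(C(=O)O)c(I)c1
F6 | step 7 | 2,4-dimethoxy-6-{7-[(2S,5R,7S)-7-methyl-1,6-dioxaspiro[4.4]nonan-2-yl]heptanoyl}benzoic acid | COc1cc(OC)c(C(=O)O)c(c1)C(=O)CCCCCC[C@H]1CC[C@@]2(CC[C@H](C)O2)O1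
F7 | step 7 | 2-{(1R)-1-hydroxy-7-[(2S,5R,7S)-7-methyl-1,6-dioxaspiro[4.4]nonan-2-yl]heptyl}-4,6-dimethoxybenzoic acid | COc1cc(OC)c(C(=O)O)c(c1)[C@H](O)CCCCCC[C@H]1CC[C@@]2(CC[C@H](C)O2)O1
F8 | step 5 | (S)-hex-5-yn-2-ol | C#CCC[C@H](C)O
F9 | step 5 | (2S,8S)-15-(2-bromo-3,5-dimethoxyphenyl)pentadeca-5,14-diyne-2,8-diol | COc1cc(OC)c(Br)c(c1)C#CCCCCC[C@H](O)CC#CCC[C@H](C)O
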